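The 2,3-dimethoxy-1,4-benzoquinone ring is disconnected into the four-carbon ring of dimethyl squarate (quinone C1–C4: both carbonyls and both methoxylated carbons) and the two carbons of a terminal alkyne (C5, which carries the chroman, and C6–H). The key step is a thermal Moore rearrangement: a 4-alkynyl-4-hydroxycyclobutenone opens to an enynylketene that recloses to the six-membered quinone in one operation, at the correct oxidation level and with full regiocontrol. Its precursor is the squarate adduct of (S)-3-ethynyl-6,7,8-trimethoxychromane, whose single stereocentre (chroman C3, propargylic) is set earlier by asymmetric hydrogenation of a 2H-chromene allylic alcohol and is not touched by the ring expansion.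

Key step: step 8

Remarks on the chemistry:
- The stereocentre of the target reads as (3S) from the SMILES (priorities: OCH2 (C2) > quinonyl > benzylic CH2 (C4) > H).
- 2,3,4-Trimethoxyphenol is treated as a catalogue compound.
- The carbinol carbon of 11 forms as both epimers; it becomes a carbonyl carbon in step 8, so its configuration is of no consequence.

Step 1
Reactants: 1 2,3,4-trimethoxyphenol
Product: 2 2-hydroxy-3,4,5-trimethoxybenzaldehyde
Conditions: (CH2O)n, MgCl2, Et3N, MeCN, reflux; then 1 M HCl
Reagents that add atoms: paraformaldehyde (as formaldehyde), C=O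
Why: Magnesium-phenoxide-directed ortho-formylation (Casnati–Skattebøl reaction): formaldehyde is delivered to the only free ortho position and a second formaldehyde accepts hydride from the resulting benzylic alkoxide, so one regioisomer of the salicylaldehyde is expected.

Step 2
Reactants: 2 2-hydroxy-3,4,5-trimethoxybenzaldehyde; 3 acrolein
Product: 4 6,7,8-trimethoxy-2H-chromene-3-carbaldehyde
Conditions: K2CO3 (0.3 equiv), 1,4-dioxane, reflux
Reagents that add atoms: none
Why: Base-mediated oxa-Michael addition of the phenoxide to acrolein followed by intramolecular aldol condensation onto the aryl aldehyde (the standard salicylaldehyde–acrolein 2H-chromene annulation), which should place the formyl group at C3 and the former aryl aldehyde carbon at C4.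

Step 3
Reactants: 4 6,7,8-trimethoxy-2H-chromene-3-carbaldehyde
Product: 5 (6,7,8-trimethoxy-2H-chromen-3-yl)methanol
Conditions: NaBH4, CeCl3·7H2O, MeOH, 0 °C
Reagents that add atoms: none
Why: Luche 1,2-reduction of the conjugated aldehyde, which should leave the C3=C4 alkene and the aryl ethers untouched.

Step 4
Reactants: 5 (6,7,8-trimethoxy-2H-chromen-3-yl)methanol
Product: 6 [(3S)-6,7,8-trimethoxy-3,4-dihydro-2H-chromen-3-yl]methanol
Conditions: H2 (50 bar), [Ir(cod)(L*)]BArF (1 mol %, L* = chiral phosphine–oxazoline of the PHOX family), CH2Cl2, rt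
Reagents that add atoms: none
Why: Iridium–N,P-catalysed asymmetric hydrogenation of a trisubstituted, aryl-conjugated allylic alcohol (the (E)-2-alkyl-3-arylallyl alcohol substrate class): the C3 stereocentre is set by catalyst-controlled delivery of H2 to one face of the C3=C4 bond, the ligand antipode being chosen in a pilot run so that the (S)-alcohol results.

Step 5
Reactants: 6 [(3S)-6,7,8-trimethoxy-3,4-dihydro-2H-chromen-3-yl]methanol
Product: 7 (3R)-6,7,8-trimethoxy-3,4-dihydro-2H-chromene-3-carbaldehyde
Conditions: Dess–Martin periodinane, CH2Cl2, 0 °C to rt; used crude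
Reagents that add atoms: none
Why: Dess–Martin oxidation stops at the aldehyde under near-neutral, non-enolising conditions, so the α-stereocentre should be retained (the descriptor becomes R only because the formyl group outranks C2).

Step 6
Reactants: 7 (3R)-6,7,8-trimethoxy-3,4-dihydro-2H-chromene-3-carbaldehyde
Product: 8 (3S)-3-ethynyl-6,7,8-trimethoxy-3,4-dihydro-2H-chromene
Conditions: dimethyl (1-diazo-2-oxopropyl)phosphonate, K2CO3, MeOH, 0 °C to rt
Reagents that add atoms: Ohira–Bestmann reagent, CC(=O)C(=[N+]=[N-])P(=O)(OC)OC
Why: Seyferth–Gilbert homologation in the Ohira–Bestmann variant converts the formyl carbon into the internal alkyne carbon with retention at C3, the addition/cycloelimination at 0 °C being expected to outpace enolisation of the α-branched aldehyde.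

Step 7
Reactants: 8 (3S)-3-ethynyl-6,7,8-trimethoxy-3,4-dihydro-2H-chromene; 9 dimethyl squarate (3,4-dimethoxycyclobut-3-ene-1,2-dione)
Product: 11 4-hydroxy-2,3-dimethoxy-4-{[(3S)-6,7,8-trimethoxy-3,4-dihydro-2H-chromen-3-yl]ethynyl}cyclobut-2-en-1-one (both carbinol epimers), via lithium [(3S)-6,7,8-trimethoxychroman-3-yl]acetylide 10 (not isolated)
Conditions: n-BuLi (1.0 equiv), THF, −78 °C; cannulated into 9, THF, −78 °C; aq. NH4Cl, −78 °C
Reagents that add atoms: none
Why: 1,2-Addition of a lithium acetylide to one of the two equivalent carbonyl groups of dimethyl squarate, a standard entry to 4-alkynyl-4-hydroxycyclobutenones; inverse addition at −78 °C limits double addition, and the new carbinol centre, formed without control, is erased in step 8.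

Step 8
Reactants: 11 4-hydroxy-2,3-dimethoxy-4-{[(3S)-6,7,8-trimethoxy-3,4-dihydro-2H-chromen-3-yl]ethynyl}cyclobut-2-en-1-one
Product: 14 abruquinone B, 2,3-dimethoxy-5-[(3S)-6,7,8-trimethoxy-3,4-dihydro-2H-chromen-3-yl]cyclohexa-2,5-diene-1,4-dione, via (Z)-enynylketene 12 (not isolated), via phenoxyl/aryl σ-diradical 13 (not isolated)
Conditions: p-xylene (degassed, 0.01 M), 138 °C
Reagents that add atoms: none
Why: Thermal 4π-conrotatory opening of the cyclobutenone breaks the C1–C4 bond with the hydroxyl rotating outward (donor torquoselectivity), which places the alkynyl group cis to the ketene in (Z)-enynylketene 12. The ketene carbon then bonds to the distal alkyne carbon to give the aromatic diradical 13, and transfer of the hydroxyl hydrogen to the adjacent aryl radical carbon releases the quinone; this is the Moore rearrangement of 4-alkynyl-4-hydroxycyclobutenones, its closest relative being the Myers–Saito-type cycloaromatisation of enyne-allenes. The one ring formed, the quinone, closes in a 6-endo-dig mode on the alkyne, so the four squarate carbons become C1–C4 and the alkyne carbons become C6–H and C5 bearing the chroman. No stereocentre is created: the carbinol centre of 11 becomes a carbonyl carbon, and chroman C3 takes part in no bond change and sees only neutral thermal conditions. The selectivity needed is 6-endo over 5-exo closure (which would give a 2-alkylidenecyclopentene-1,3-dione); the sec-alkyl substituent on the alkyne offers no stabilisation to the vinyl radical of the 5-exo path, so the six-ring diradical should dominate, and the free O–H is a fast internal hydrogen source that should outrun attack of the aryl radical on the chroman arene.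

Compound list
1 | 2,3,4-trimethoxyphenol | COc1ccc(O)c(OC)c1OC | starting material
2 | 2-hydroxy-3,4,5-trimethoxybenzaldehyde | COc1cc(C=O)c(O)c(OC)c1OC | intermediate
3 | acrolein | C=CC=O | starting material
4 | 6,7,8-trimethoxy-2H-chromene-3-carbaldehyde | COc1cc2C=C(C=O)COc2c(OC)c1OC | intermediate
5 | (6,7,8-trimethoxy-2H-chromen-3-yl)methanol | COc1cc2C=C(CO)COc2c(OC)c1OC | intermediate
6 | [(3S)-6,7,8-trimethoxy-3,4-dihydro-2H-chromen-3-yl]methanol | OC[C@H]1COc2c(cc(OC)c(OC)c2OC)C1 | intermediate
7 | (3R)-6,7,8-trimethoxy-3,4-dihydro-2H-chromene-3-carbaldehyde | O=C[C@H]1COc2c(cc(OC)c(OC)c2OC)C1 | intermediate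
8 | (3S)-3-ethynyl-6,7,8-trimethoxy-3,4-dihydro-2H-chromene | C#C[C@H]1COc2c(cc(OC)c(OC)c2OC)C1 | intermediate
9 | dimethyl squarate (3,4-dimethoxycyclobut-3-ene-1,2-dione) | COC1=C(OC)C(=O)C1=O | starting material
10 | lithium [(3S)-6,7,8-trimethoxychroman-3-yl]acetylide | [Li]C#C[C@H]1COc2c(cc(OC)c(OC)c2OC)C1 | intermediate
11 | 4-hydroxy-2,3-dimethoxy-4-{[(3S)-6,7,8-trimethoxy-3,4-dihydro-2H-chromen-3-yl]ethynyl}cyclobut-2-en-1-one (both carbinol epimers) | COC1=C(OC)C(O)(C#C[C@H]2COc3c(cc(OC)c(OC)c3OC)C2)C1=O | intermediate
12 | (3Z)-4-hydroxy-2,3-dimethoxy-6-[(3S)-6,7,8-trimethoxy-3,4-dihydro-2H-chromen-3-yl]hexa-1,3-dien-5-yn-1-one (enynylketene) | O=C=C(OC)/C(OC)=C(/O)C#C[C@H]1COc2c(cc(OC)c(OC)c2OC)C1 | intermediate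
13 | diradical: 4-hydroxy-2,3-dimethoxy-6-[(3S)-6,7,8-trimethoxychroman-3-yl]benzene with an oxyl radical at C1 and an aryl σ-radical at C5 | [O]c1c(OC)c(OC)c(O)[c]c1[C@H]2COc3c(cc(OC)c(OC)c3OC)C2 | intermediate
14 | abruquinone B, 2,3-dimethoxy-5-[(3S)-6,7,8-trimethoxy-3,4-dihydro-2H-chromen-3-yl]cyclohexa-2,5-diene-1,4-dione | COC1=C(OC)C(=O)C([C@H]2COc3c(cc(OC)c(OC)c3OC)C2)=CC1=O | target

Total step count: 8
Longest linear sequence: 8 steps (1 to 14); acrolein 3 and dimethyl squarate 9 enter as purchased.

Steps most likely to fail

1. Step 8 (key step). Two processes could erode the quinone. The enynylketene may partly close in the 5-exo mode. The aryl σ-radical of the diradical may add to the electron-rich chroman arene, or abstract hydrogen intermolecularly, before the O–H shift.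
Fallback: a closed-shell ring expansion of the same squarate four-ring, setting out from aldehyde 7 and coming back at target 14. Takai olefination of 7 (CHI3, CrCl2, THF, 0 °C) should give (3S)-3-[(E)-2-iodoethenyl]-6,7,8-trimethoxychroman F1. Iodine–lithium exchange (t-BuLi, Et2O, −78 °C) should give the (E)-alkenyllithium F2, which is added to dimethyl squarate 9 at −78 °C to give the 4-alkenyl-4-hydroxycyclobutenone F3. Heating F3 in toluene (110 °C) should expand the ring by electrocyclic opening, 6π-closure of the resulting dienylketene and tautomerisation, giving the hydroquinone F4. Oxidation of F4 (Ag2O, Et2O, rt) should give 14. No radical intermediate is involved, so neither the five-ring closure nor radical trapping can occur.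

2. Step 4. Face discrimination by the iridium catalyst may be incomplete, because C3 carries two similar CH2–O substituents. The acidic iridium hydride may also isomerise the allylic alcohol to the saturated aldehyde without stereocontrol.
Fallback: the stereo-defining step is moved to the acid oxidation level, setting out from aldehyde 4 and coming back at alcohol 6. Pinnick oxidation of 4 (NaClO2, NaH2PO4, 2-methyl-2-butene, t-BuOH/H2O) should give 6,7,8-trimethoxy-2H-chromene-3-carboxylic acid F5. Carboxylate-directed asymmetric hydrogenation of this cyclic (E)-α-substituted cinnamic acid (Ru(OAc)2(BINAP) or an Ir spiro-phosphine–oxazoline catalyst, H2, MeOH, Et3N) should give the (3R)-chroman-3-carboxylic acid F6. This acid is crystalline, so its enantiopurity can be raised by recrystallisation of its 1-phenylethylammonium salt. Reduction with BH3·SMe2 (THF, 0 °C to rt) should give 6.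

3. Step 6. K2CO3/MeOH may enolise the α-branched, β-aryloxy aldehyde during the homologation, possibly with reversible retro-oxa-Michael ring opening, which would epimerise C3.
Fallback: a base-free homologation, setting out from aldehyde 7 and coming back at lithium acetylide 10. Corey–Fuchs olefination of 7 (CBr4, PPh3, CH2Cl2, 0 °C) should give (3S)-3-(2,2-dibromoethenyl)-6,7,8-trimethoxychroman F7. Treatment with n-BuLi (2 equiv, THF, −78 °C) should give 10 directly by bromine–lithium exchange and Fritsch–Buttenberg–Wiechell rearrangement. Acetylide 10 is then cannulated into 9 as in step 7, without isolating alkyne 8.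

Further compounds
F1 | step 8 | (3S)-3-[(E)-2-iodoethenyl]-6,7,8-trimethoxy-3,4-dihydro-2H-chromene | I/C=C/[C@H]1COc2c(cc(OC)c(OC)c2OC)C1
F2 | step 8 | lithium (E)-2-[(3S)-6,7,8-trimethoxychroman-3-yl]ethenide (alkenyllithium) | [Li]/C=C/[C@H]1COc2c(cc(OC)c(OC)c2OC)C1
F3 | step 8 | 4-hydroxy-2,3-dimethoxy-4-{(E)-2-[(3S)-6,7,8-trimethoxy-3,4-dihydro-2H-chromen-3-yl]ethenyl}cyclobut-2-en-1-one (both carbinol epimers) | COC1=C(OC)C(O)(/C=C/[C@H]2COc3c(cc(OC)c(OC)c3OC)C2)C1=O
F4 | step 8 | 2,3-dimethoxy-5-[(3S)-6,7,8-trimethoxy-3,4-dihydro-2H-chromen-3-yl]benzene-1,4-diol | COc1c(OC)c(O)c([C@H]2COc3c(cc(OC)c(OC)c3OC)C2)cc1O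
F5 | step 4 | 6,7,8-trimethoxy-2H-chromene-3-carboxylic acid | COc1cc2C=C(C(=O)O)COc2c(OC)c1OC
F6 | step 4 | (3R)-6,7,8-trimethoxy-3,4-dihydro-2H-chromene-3-carboxylic acid | OC(=O)[C@H]1COc2c(cc(OC)c(OC)c2OC)C1
F7 | step 6 | (3S)-3-(2,2-dibromoethenyl)-6,7,8-trimethoxy-3,4-dihydro-2H-chromene | BrC(Br)=C[C@H]1COc2c(cc(OC)c(OC)c2OC)C1
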